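Assumptions: the three ester groups are read from the SMILES as angelates, (Z)-2-methylbut-2-enoates. (R)-(−)-Carvone, angelic acid, 2,4,6-trichlorobenzoyl chloride, 3-methylbut-2-en-1-ol, B2pin2, (S)-TRIP and the D-fructose-derived Shi ketone are taken as commercial. "C8" is the side-chain carbinol carbon and "C10" the side-chain oxirane CH.

## Retrosynthetic overview

1. The side-chain oxirane is made last, by Shi epoxidation of the prenyl-type alkene of a tris-angelate diene (sets C10).
2. The tris-angelate comes from a C8 carbinol; its C8–C9 bond and C8 stereocentre come from an enal plus a tertiary allylboronate (new acid-catalysed linear prenylboration).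
3. The enal comes from an isopropenyl epoxy bis-angelate by ene-chlorination and N-oxide oxidation.
4. The epoxy bis-angelate comes from (R)-carvone by α′-hydroxylation, Luche reduction, hydroxyl-directed epoxidation and bis-angeloylation with a preformed angelic mixed anhydride.
5. Ring order: cyclohexane (from carvone), then the ring-fused oxirane, then the side-chain oxirane.

## Route

Step 1
Reactants: 1 (R)-(−)-carvone
Product: 3 (5S,6S)-6-hydroxy-2-methyl-5-(prop-1-en-2-yl)cyclohex-2-en-1-one (trans-6-hydroxycarvone), via sodium dienolate 2 (not isolated)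
Conditions: NaN(SiMe3)2 (1.1 equiv), THF, −78 °C; 2-(phenylsulfonyl)-3-phenyloxaziridine (1.3 equiv), −78 °C; AcOH quench
Reagents that add atoms: 2-(phenylsulfonyl)-3-phenyloxaziridine, O=S(=O)(c1ccccc1)N1OC1c1ccccc1
Why: Kinetic α′-deprotonation gives the cross-conjugated dienolate, and electrophilic oxygen transfer (Davis enolate hydroxylation) occurs anti to the adjacent isopropenyl group, setting the 5,6-trans carbinol (minor cis isomer removed by chromatography).

Step 2
Reactants: 3 (5S,6S)-6-hydroxycarvone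
Product: 4 (1S,2S,6S)-3-methyl-6-(prop-1-en-2-yl)cyclohex-3-ene-1,2-diol
Conditions: NaBH4 (1.1 equiv), CeCl3·7H2O (1.1 equiv), MeOH, −40 °C
Reagents that add atoms: none
Why: Luche 1,2-reduction with axial hydride delivery, as in carvone to cis-carveol, gives the equatorial allylic alcohol, trans to the neighbouring hydroxyl and cis to the isopropenyl-bearing carbon.

Step 3
Reactants: 4 (1S,2S,6S)-3-methyl-6-(prop-1-en-2-yl)cyclohex-3-ene-1,2-diol
Product: 5 (1R,2R,3S,4S,6S)-1-methyl-4-(prop-1-en-2-yl)-7-oxabicyclo[4.1.0]heptane-2,3-diol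
Conditions: VO(acac)2 (3 mol%), t-BuOOH (1.15 equiv, decane), CH2Cl2, 0 °C → rt
Reagents that add atoms: tert-butyl hydroperoxide, CC(C)(C)OO
Why: Hydroxyl-directed vanadium-catalysed epoxidation: the allylic OH binds the vanadium alkylperoxide and delivers oxygen to its own face of the ring alkene, setting both oxirane carbons cis to that OH, while the isopropenyl group (no allylic OH) reacts far more slowly.

Step 4
Reactants: 6 angelic acid [(2Z)-2-methylbut-2-enoic acid]
Product: 7 (2Z)-2-methylbut-2-enoic 2,4,6-trichlorobenzoic anhydride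
Conditions: 2,4,6-Cl3C6H2COCl (1.0 equiv), Et3N (1.05 equiv), PhMe, 0 °C → rt, 2 h; Et3N·HCl filtered off under argon; filtrate concentrated and kept as a PhMe stock solution at −20 °C (one batch, enough for steps 5 and 11)
Reagents that add atoms: 2,4,6-trichlorobenzoyl chloride, O=C(Cl)c1c(Cl)cc(Cl)cc1Cl
Why: Yamaguchi mixed-anhydride formation: the triethylammonium carboxylate is acylated at oxygen by the hindered aroyl chloride without a nucleophilic catalyst, so the Z alkene is untouched, and the two ortho chlorines shield the aroyl carbonyl so that later alcoholysis occurs at the angeloyl carbonyl.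

Step 5
Reactants: 5 epoxy diol; 7 angelic 2,4,6-trichlorobenzoic mixed anhydride
Product: 8 (1S,2R,3S,4S,6S)-1-methyl-4-(prop-1-en-2-yl)-7-oxabicyclo[4.1.0]heptane-2,3-diyl bis[(2Z)-2-methylbut-2-enoate]
Conditions: 7 (4 equiv, PhMe solution), Et3N (2.5 equiv, acid buffer), PhMe, 80 °C
Reagents that add atoms: none
Why: Yamaguchi-type mixed-anhydride acylation without a nucleophilic catalyst transfers the angeloyl group with retention of Z geometry; no stereocentre is touched, and the cis relation of the neighbouring oxygen to the oxirane excludes Payne rearrangement (the C1 descriptor changes from R to S only through CIP priorities).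

Step 6
Reactants: 8 epoxy bis-angelate
Product: 9 (1S,2R,3S,4S,6S)-4-(3-chloroprop-1-en-2-yl)-1-methyl-7-oxabicyclo[4.1.0]heptane-2,3-diyl bis[(2Z)-2-methylbut-2-enoate]
Conditions: Ca(OCl)2 (0.7 equiv), CO2 (dry ice), CH2Cl2/H2O, 0 °C
Reagents that add atoms: calcium hypochlorite, [Ca+2].[O-]Cl.[O-]Cl
Why: Ene-type allylic chlorination by HOCl made in the flask: electrophilic chlorine adds to the terminal carbon of the only electron-rich alkene and a methyl proton is lost with double-bond shift, while the conjugated angelate alkenes are too electron-poor to react.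

Step 7
Reactants: 9 allylic chloride
Product: 11 (1S,2R,3S,4S,6S)-1-methyl-4-(3-oxoprop-1-en-2-yl)-7-oxabicyclo[4.1.0]heptane-2,3-diyl bis[(2Z)-2-methylbut-2-enoate], via alkoxymorpholinium chloride 10 (not isolated)
Conditions: N-methylmorpholine N-oxide (5 equiv), 4 Å MS, MeCN, 40 °C
Reagents that add atoms: N-methylmorpholine N-oxide, C[N+]1([O-])CCOCC1
Why: Amine-oxide oxidation of an allylic halide (Ganem/Kornblum type): SN2 O-alkylation of the N-oxide followed by base-induced N–O fragmentation gives the 2-substituted acrolein without touching esters, oxirane or stereocentres.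

Step 8
Reactants: 12 3-methylbut-2-en-1-ol (prenol)
Product: 13 methyl 3-methylbut-2-en-1-yl carbonate
Conditions: ClCO2Me (1.2 equiv), pyridine, CH2Cl2, 0 °C
Reagents that add atoms: methyl chloroformate, COC(=O)Cl
Why: Standard O-acylation of a primary allylic alcohol with a chloroformate.

Step 9
Reactants: 13 methyl prenyl carbonate
Product: 14 4,4,5,5-tetramethyl-2-(2-methylbut-3-en-2-yl)-1,3,2-dioxaborolane (α,α-dimethylallyl-Bpin)
Conditions: B2pin2 (1.2 equiv), CuCl (5 mol%), Xantphos (5 mol%), KOt-Bu (10 mol%), THF, rt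
Reagents that add atoms: bis(pinacolato)diboron, CC1(C)OB(OC1(C)C)B1OC(C)(C)C(C)(C)O1
Why: Copper-boryl γ-selective (SN2′) allylic substitution: borylcupration places boron on the γ-carbon and β-elimination of the carbonate unveils the vinyl group, giving the achiral tertiary allylboronate.

Step 10
Reactants: 11 enal; 14 α,α-dimethylallyl-Bpin
Product: 16 (1S,2R,3S,4S,6S)-4-[(3S)-3-hydroxy-6-methylhepta-1,5-dien-2-yl]-1-methyl-7-oxabicyclo[4.1.0]heptane-2,3-diyl bis[(2Z)-2-methylbut-2-enoate], via pinacol borate ester 15 (not isolated)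
Conditions: 14 (1.5 equiv), (S)-TRIP [(S)-3,3′-bis(2,4,6-triisopropylphenyl)-1,1′-binaphthyl-2,2′-diyl hydrogen phosphate] (10 mol%), 4 Å MS, PhMe, −30 → 0 °C; H2O work-up
Reagents that add atoms: none
Why: Proposed new method: chiral-phosphoric-acid-catalysed, catalyst-controlled linear prenylboration with a tertiary α,α-dimethylallyl pinacol boronate; allylboration through a closed six-membered chair transition state must proceed with allylic transposition, so the unhindered CH2 terminus of 14 bonds to the aldehyde carbon and the CMe2 end becomes the trisubstituted alkene (no E/Z issue, both α-substituents being methyl), while the acid activates the boronate by hydrogen bonding to a pinacol oxygen and holds the formyl C–H with its P=O, and the (S)-acid is chosen because the (R)-acid directs allyl-Bpin to the Re face of aryl and alkenyl aldehydes, so Si-face attack sets 8S over the remote ring stereocentres; the closest known reaction type is the chiral-phosphoric-acid-catalysed allyl- and crotylboration of aldehydes with primary allyl pinacol boronates, together with uncatalysed γ-selective allylboration by α-substituted allylboronates, neither shown for a tertiary α,α-dialkylallyl boronate used as an enantioselective linear prenyl donor on an α-branched enal.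

Step 11
Reactants: 16 C8 alcohol; 7 angelic 2,4,6-trichlorobenzoic mixed anhydride
Product: 17 (1S,2R,3S,4S,6S)-1-methyl-4-[(3S)-6-methyl-3-{[(2Z)-2-methylbut-2-enoyl]oxy}hepta-1,5-dien-2-yl]-7-oxabicyclo[4.1.0]heptane-2,3-diyl bis[(2Z)-2-methylbut-2-enoate]
Conditions: 7 (3 equiv, PhMe solution from step 4), Et3N (2 equiv, acid buffer), PhMe, 70 °C
Reagents that add atoms: none
Why: The same mixed-anhydride acylation as in step 5; acylation at oxygen leaves the C8–O bond intact, so 8S is retained and the angelate stays Z.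

Step 12
Reactants: 17 tris-angelate diene
Product: 18 target, (1S,2R,3S,4S,6S)-4-[(3S)-4-[(2R)-3,3-dimethyloxiran-2-yl]-3-{[(2Z)-2-methylbut-2-enoyl]oxy}but-1-en-2-yl]-1-methyl-7-oxabicyclo[4.1.0]heptane-2,3-diyl bis[(2Z)-2-methylbut-2-enoate]
Conditions: D-fructose-derived Shi ketone (0.3 equiv), KHSO5 (as Oxone, 2KHSO5·KHSO4·K2SO4, 1.5 equiv), K2CO3, Bu4NHSO4 (5 mol%), Na2B4O7 buffer (pH 10.5), MeCN/CH2(OMe)2 1:2, 0 °C
Reagents that add atoms: potassium peroxymonosulfate, [K+].[O-]S(=O)(=O)OO
Why: Shi asymmetric epoxidation: the chiral dioxirane attacks the only electron-rich trisubstituted alkene through the spiro transition state, which for the D-fructose ketone gives the 10R oxirane (same sense as the (R,R)-epoxides from trans-disubstituted and trisubstituted alkenes); the acyloxy-flanked 1,1-disubstituted alkene and the three conjugated angelate alkenes are much less reactive.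

## Compound list

1 | (R)-(−)-carvone, (5R)-2-methyl-5-(prop-1-en-2-yl)cyclohex-2-en-1-one | C=C(C)[C@@H]1CC=C(C)C(=O)C1 | starting material
2 | sodium (3R)-6-methyl-3-(prop-1-en-2-yl)cyclohexa-1,5-dien-1-olate (kinetic dienolate of 1, not isolated) | C=C(C)[C@@H]1CC=C(C)C([O-])=C1.[Na+] | intermediate
3 | (5S,6S)-6-hydroxy-2-methyl-5-(prop-1-en-2-yl)cyclohex-2-en-1-one (OH trans to isopropenyl) | C=C(C)[C@@H]1CC=C(C)C(=O)[C@H]1O | intermediate
4 | (1S,2S,6S)-3-methyl-6-(prop-1-en-2-yl)cyclohex-3-ene-1,2-diol (trans-diol, allylic OH cis to isopropenyl) | C=C(C)[C@@H]1CC=C(C)[C@H](O)[C@H]1O | intermediate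
5 | (1R,2R,3S,4S,6S)-1-methyl-4-(prop-1-en-2-yl)-7-oxabicyclo[4.1.0]heptane-2,3-diol (oxirane cis to the 2-OH) | C=C(C)[C@@H]1C[C@@H]2O[C@]2(C)[C@H](O)[C@H]1O | intermediate
6 | angelic acid, (2Z)-2-methylbut-2-enoic acid | C/C=C(/C)C(=O)O | starting material
7 | (2Z)-2-methylbut-2-enoic 2,4,6-trichlorobenzoic anhydride (kept as a PhMe stock solution) | C/C=C(/C)C(=O)OC(=O)c1c(Cl)cc(Cl)cc1Cl | intermediate
8 | (1S,2R,3S,4S,6S)-1-methyl-4-(prop-1-en-2-yl)-7-oxabicyclo[4.1.0]heptane-2,3-diyl bis[(2Z)-2-methylbut-2-enoate] | C=C(C)[C@@H]1C[C@@H]2O[C@]2(C)[C@H](OC(=O)/C(C)=C\C)[C@H]1OC(=O)/C(C)=C\C | intermediate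
9 | (1S,2R,3S,4S,6S)-4-(3-chloroprop-1-en-2-yl)-1-methyl-7-oxabicyclo[4.1.0]heptane-2,3-diyl bis[(2Z)-2-methylbut-2-enoate] | C=C(CCl)[C@@H]1C[C@@H]2O[C@]2(C)[C@H](OC(=O)/C(C)=C\C)[C@H]1OC(=O)/C(C)=C\C | intermediate
10 | N-alkoxy-N-methylmorpholinium chloride of 9 (CH2Cl replaced by CH2–O–N+(CH3) of the morpholine, chloride counter-ion, ring stereocentres as in 9; not isolated) | C=C(CO[N+]1(C)CCOCC1)[C@@H]1C[C@@H]2O[C@]2(C)[C@H](OC(=O)/C(C)=C\C)[C@H]1OC(=O)/C(C)=C\C.[Cl-] | intermediate
11 | (1S,2R,3S,4S,6S)-1-methyl-4-(3-oxoprop-1-en-2-yl)-7-oxabicyclo[4.1.0]heptane-2,3-diyl bis[(2Z)-2-methylbut-2-enoate] | C=C(C=O)[C@@H]1C[C@@H]2O[C@]2(C)[C@H](OC(=O)/C(C)=C\C)[C@H]1OC(=O)/C(C)=C\C | intermediate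
12 | 3-methylbut-2-en-1-ol (prenol) | CC(C)=CCO | starting material
13 | methyl 3-methylbut-2-en-1-yl carbonate | CC(C)=CCOC(=O)OC | intermediate
14 | 4,4,5,5-tetramethyl-2-(2-methylbut-3-en-2-yl)-1,3,2-dioxaborolane | C=CC(C)(C)B1OC(C)(C)C(C)(C)O1 | intermediate
15 | pinacol borate ester of 16 (C8–O–Bpin, 8S; not isolated) | C=C([C@H](CC=C(C)C)OB1OC(C)(C)C(C)(C)O1)[C@@H]1C[C@@H]2O[C@]2(C)[C@H](OC(=O)/C(C)=C\C)[C@H]1OC(=O)/C(C)=C\C | intermediate
16 | (1S,2R,3S,4S,6S)-4-[(3S)-3-hydroxy-6-methylhepta-1,5-dien-2-yl]-1-methyl-7-oxabicyclo[4.1.0]heptane-2,3-diyl bis[(2Z)-2-methylbut-2-enoate] | C=C([C@H](CC=C(C)C)O)[C@@H]1C[C@@H]2O[C@]2(C)[C@H](OC(=O)/C(C)=C\C)[C@H]1OC(=O)/C(C)=C\C | intermediate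
17 | (1S,2R,3S,4S,6S)-1-methyl-4-[(3S)-6-methyl-3-{[(2Z)-2-methylbut-2-enoyl]oxy}hepta-1,5-dien-2-yl]-7-oxabicyclo[4.1.0]heptane-2,3-diyl bis[(2Z)-2-methylbut-2-enoate] | C=C([C@H](CC=C(C)C)OC(=O)/C(C)=C\C)[C@@H]1C[C@@H]2O[C@]2(C)[C@H](OC(=O)/C(C)=C\C)[C@H]1OC(=O)/C(C)=C\C | intermediate
18 | CNP0258231.3, (1S,2R,3S,4S,6S)-4-[(3S)-4-[(2R)-3,3-dimethyloxiran-2-yl]-3-{[(2Z)-2-methylbut-2-enoyl]oxy}but-1-en-2-yl]-1-methyl-7-oxabicyclo[4.1.0]heptane-2,3-diyl bis[(2Z)-2-methylbut-2-enoate] | C=C([C@H](C[C@H]1OC1(C)C)OC(=O)/C(C)=C\C)[C@@H]1C[C@@H]2O[C@]2(C)[C@H](OC(=O)/C(C)=C\C)[C@H]1OC(=O)/C(C)=C\C | target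

## Step count and risks

Total step count: 12. Longest linear sequence: 9 steps (steps 1–3, 5–7 and 10–12, from (R)-carvone); step 4 makes the acylating agent and steps 8–9 make the boronate.

Three steps most likely to fail:

**Step 10 (proposed new prenylboration).** The tertiary boronate may react sluggishly because one methyl is forced axial in the chair transition state. The acid catalyst may give lower facial control than with primary allylboronates, or may attack the oxirane. The fallback uses known chemistry and sets out from enal 11. The established chiral-phosphoric-acid-catalysed allylboration with commercial allyl-Bpin ((S)-TRIP, PhMe, −30 °C) gives the pinacol borate ester of the allyl adduct F1. Aqueous work-up gives the terminal homoallylic alcohol F2. Cross-metathesis of F2 with excess 2-methylbut-2-ene (second-generation Grubbs catalyst, RuCl2(=CHPh)(PCy3)(H2IMes), CH2Cl2, 40 °C) turns the vinyl group into the dimethylvinyl group and comes back to the route at 16. The hindered 1,1-disubstituted alkene and the angelates are inert in the metathesis.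

**Step 7 (allylic chloride to enal with the amine oxide).** O-alkylation by a chloride can be slow, SN2′ or elimination can compete, and the 2-substituted acrolein can isomerise or polymerise. The fallback sets out from chloride 9. Displacement with HCO2Na (Bu4NI cat., DMF, 50 °C) gives the allylic formate F3. Selective methanolysis of the formate (KHCO3, MeOH, 0 °C; the hindered conjugated angelates survive) gives the allylic alcohol F4. Oxidation with MnO2 (CH2Cl2, rt) comes back to the route at enal 11.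

**Step 5 (bis-angeloylation of the hindered epoxy diol).** The second acylation, next to the quaternary oxirane carbon, may stall. Forcing it risks angelate-to-tiglate isomerisation or oxirane opening. The fallback builds the Z-alkenes on the substrate and sets out from epoxy diol 5. Both hydroxyls are esterified with the unhindered 2-[bis(2,2,2-trifluoroethoxy)phosphoryl]propanoic acid (EDC·HCl, DMAP, CH2Cl2, rt) to give the bis(phosphonopropanoate) F5. Treatment with KN(SiMe3)2 and 18-crown-6 (THF, −78 °C) gives the dipotassium bis(phosphonate carbanion) F6. Acetaldehyde then effects a double Still–Gennari Z-selective olefination and comes back to the route at bis-angelate 8.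

## Further compounds

F1 | step 10 | pinacol borate ester of F2 (C8–O–Bpin, 8S; not isolated) | C=C([C@H](CC=C)OB1OC(C)(C)C(C)(C)O1)[C@@H]1C[C@@H]2O[C@]2(C)[C@H](OC(=O)/C(C)=C\C)[C@H]1OC(=O)/C(C)=C\C
F2 | step 10 | (1S,2R,3S,4S,6S)-4-[(3S)-3-hydroxyhexa-1,5-dien-2-yl]-1-methyl-7-oxabicyclo[4.1.0]heptane-2,3-diyl bis[(2Z)-2-methylbut-2-enoate] | C=C([C@H](CC=C)O)[C@@H]1C[C@@H]2O[C@]2(C)[C@H](OC(=O)/C(C)=C\C)[C@H]1OC(=O)/C(C)=C\C
F3 | step 7 | (1S,2R,3S,4S,6S)-4-[3-(formyloxy)prop-1-en-2-yl]-1-methyl-7-oxabicyclo[4.1.0]heptane-2,3-diyl bis[(2Z)-2-methylbut-2-enoate] | C=C(COC=O)[C@@H]1C[C@@H]2O[C@]2(C)[C@H](OC(=O)/C(C)=C\C)[C@H]1OC(=O)/C(C)=C\C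
F4 | step 7 | (1S,2R,3S,4S,6S)-4-(3-hydroxyprop-1-en-2-yl)-1-methyl-7-oxabicyclo[4.1.0]heptane-2,3-diyl bis[(2Z)-2-methylbut-2-enoate] | C=C(CO)[C@@H]1C[C@@H]2O[C@]2(C)[C@H](OC(=O)/C(C)=C\C)[C@H]1OC(=O)/C(C)=C\C
F5 | step 5 | (1S,2R,3S,4S,6S)-1-methyl-4-(prop-1-en-2-yl)-7-oxabicyclo[4.1.0]heptane-2,3-diyl bis{2-[bis(2,2,2-trifluoroethoxy)phosphoryl]propanoate} (epimer mixture at the two phosphonate α-carbons) | C=C(C)[C@@H]1C[C@@H]2O[C@]2(C)[C@H](OC(=O)C(C)P(=O)(OCC(F)(F)F)OCC(F)(F)F)[C@H]1OC(=O)C(C)P(=O)(OCC(F)(F)F)OCC(F)(F)F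
F6 | step 5 | dipotassium bis(phosphonate carbanion) of F5 (not isolated) | C=C(C)[C@@H]1C[C@@H]2O[C@]2(C)[C@H](OC(=O)[C-](C)P(=O)(OCC(F)(F)F)OCC(F)(F)F)[C@H]1OC(=O)[C-](C)P(=O)(OCC(F)(F)F)OCC(F)(F)F.[K+].[K+]
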